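**Retrosynthetic overview**
1. The oxirane is the only ring and is closed last: α-chloro aldehyde 14 plus a CH2 unit (chloromethyllithium addition under Cornforth control, then ring closure).
2. C3–Cl/C4–Br: catalyst-controlled anti bromochlorination of the (E)-allylic alcohol 12.
3. C3–C2 and C3–CH3: two boron 1,2-metallate shifts on an acetylene linchpin (Matteson homologation of alkenyl boronate 9; acid-triggered 1,2-methyl shift in alkynyl boronate complex 8).
4. C4–C5: C-alkylation of the lithiated ethynylboronate complex 7 with triflate 3.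
5. C6–Br/C7–Cl: enantioselective bromochlorination of prenol 1.

Assumption: the sense of induction of the titanium/Schiff-base bromochlorination catalyst is fixed by the ligand enantiomer, so the ligand is specified by the product configuration it must deliver; target atoms are numbered C1–C8 along the octane chain (oxirane C1–C2).

**Step 1**
Reactants: 1 3-methylbut-2-en-1-ol (prenol)
Product: 2 (2R)-2-bromo-3-chloro-3-methylbutan-1-ol
Conditions: NBS, ClTi(OiPr)3, chiral tridentate Schiff-base ligand (20 mol%, enantiomer giving the 2R bromide), hexanes, −20 °C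
Reagents that add atoms: N-bromosuccinimide O=C1CCC(=O)N1Br; chlorotitanium triisopropoxide CC(C)O[Ti](Cl)(OC(C)C)OC(C)C
Why: Enantioselective titanium-mediated bromochlorination of an allylic alcohol (Burns-type dihalogenation), in which the Ti-bound alkoxide and chiral Schiff base direct Br+ to one alkene face at C2 and chloride opens the bromonium ion anti at the tertiary carbon (Markovnikov), so the single new stereocentre (the future C6–Br) is set R under catalyst control.

**Step 2**
Reactants: 2 (2R)-2-bromo-3-chloro-3-methylbutan-1-ol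
Product: 3 (2R)-2-bromo-3-chloro-3-methylbutyl trifluoromethanesulfonate
Conditions: Tf2O, 2,6-lutidine, CH2Cl2, −78 °C; used at once
Reagents that add atoms: trifluoromethanesulfonic anhydride O=S(=O)(OS(=O)(=O)C(F)(F)F)C(F)(F)F
Why: O-Sulfonylation of the primary alcohol with a non-nucleophilic base at low temperature leaves the adjacent C–Br stereocentre untouched and makes C5 an SN2-competent electrophile.

**Step 3**
Reactants: 3 (2R)-2-bromo-3-chloro-3-methylbutyl trifluoromethanesulfonate; 4 acetylene
Product: 9 2-[(2Z,5R)-5-bromo-6-chloro-6-methylhept-2-en-2-yl]-4,4,5,5-tetramethyl-1,3,2-dioxaborolane, via lithium acetylide 5 (not isolated), via ethynyl ate complex 6 (not isolated), via lithiated ate complex 7 (not isolated), via alkynyl ate complex 8 (not isolated)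
Conditions: 4 (1.0 equiv, titrated THF solution), n-BuLi, THF, −78 °C; MeBpin, −78 °C; n-BuLi, −78 to −30 °C; 3, −78 to −40 °C; t-BuCO2H, −78 to 0 °C
Reagents that add atoms: methylboronic acid pinacol ester CB1OC(C)(C)C(C)(C)O1
Why: Proposed new method: the C-lithiated ethynyl(methyl)boronate complex 7 acts as a boron-masked acetylide that is alkylated at carbon by the primary triflate (SN2, no stereocentre touched, and no alkyllithium ever meets the alkyl halides), after which a hindered carboxylic acid protonates the distal alkyne carbon of ate complex 8 with concerted anti 1,2-migration of methyl from boron to carbon (1,2-metallate rearrangement, σ(B–CH3) anti-periplanar to the incoming proton), forming the C3–CH3 bond and fixing the alkene geometry (CH3 cis to the chain, Bpin trans) that is later relayed into the C3/C4 configuration; the closest known reactions are the protonation- or alkylation-induced 1,2-migrations of lithium 1-alkynyltrialkylborates and Zweifel-type electrophile-induced 1,2-metallate rearrangements of pinacol boronate complexes.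

**Step 4**
Reactants: 9 2-[(2Z,5R)-5-bromo-6-chloro-6-methylhept-2-en-2-yl]-4,4,5,5-tetramethyl-1,3,2-dioxaborolane
Product: 12 (2E,5R)-5-bromo-6-chloro-2,6-dimethylhept-2-en-1-ol, via chloromethyl ate complex 10 (not isolated), via allyl boronate 11 (not isolated)
Conditions: ICH2Cl, n-BuLi, THF, −78 °C to rt; then H2O2, aq NaOH, 0 °C
Reagents that add atoms: chloroiodomethane ClCI; hydrogen peroxide OO
Why: Matteson homologation, in which chloromethyllithium made in situ adds to boron and the alkenyl group migrates 1,2 from boron to carbon with loss of chloride and retention of double-bond geometry, followed by oxidation of the allyl boronate without allylic transposition to give the (E)-allylic alcohol with the 5R centre untouched.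

**Step 5**
Reactants: 12 (2E,5R)-5-bromo-6-chloro-2,6-dimethylhept-2-en-1-ol
Product: 13 (2R,3S,5R)-3,5-dibromo-2,6-dichloro-2,6-dimethylheptan-1-ol
Conditions: NBS, ClTi(OiPr)3, chiral tridentate Schiff-base ligand (20–30 mol%, enantiomer giving the 2R,3S product), hexanes, −20 °C
Reagents that add atoms: N-bromosuccinimide O=C1CCC(=O)N1Br; chlorotitanium triisopropoxide CC(C)O[Ti](Cl)(OC(C)C)OC(C)C
Why: Second catalyst-controlled titanium/Schiff-base bromochlorination of an allylic alcohol, in which face-selective bromonium formation and anti Markovnikov-type chloride opening at the tertiary carbon convert the (E)-alkene into the (2R,3S) bromochloride (C3 and C4 of the target), the remote 5R centre being overridden by the catalyst.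

**Step 6**
Reactants: 13 (2R,3S,5R)-3,5-dibromo-2,6-dichloro-2,6-dimethylheptan-1-ol
Product: 14 (2R,3S,5R)-3,5-dibromo-2,6-dichloro-2,6-dimethylheptanal
Conditions: Dess–Martin periodinane, NaHCO3, CH2Cl2, 0 °C to rt
Reagents that add atoms: none
Why: Dess–Martin oxidation under buffered conditions, where the quaternary α-carbon excludes both epimerisation and β-elimination of bromide.

**Step 7**
Reactants: 14 (2R,3S,5R)-3,5-dibromo-2,6-dichloro-2,6-dimethylheptanal
Product: 16 (2R)-2-[(2R,3S,5R)-3,5-dibromo-2,6-dichloro-6-methylheptan-2-yl]oxirane, via lithium alkoxide 15 (not isolated)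
Conditions: ICH2Cl, MeLi·LiBr, THF, −78 °C to rt
Reagents that add atoms: chloroiodomethane ClCI
Why: Chloromethyllithium (carbenoid formed by I/Li exchange in the presence of the aldehyde) adds to the carbonyl under Cornforth (polar Felkin–Anh) control by the α-chloro quaternary centre, attacking past the methyl group with C=O anti to C–Cl to set 2R, and the alkoxide then closes the oxirane by 3-exo-tet displacement of the primary chloride on warming (halohydrin epoxide formation).

**Compound list**
1 | 3-methylbut-2-en-1-ol (prenol) | CC(C)=CCO | starting material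
2 | (2R)-2-bromo-3-chloro-3-methylbutan-1-ol | CC(C)(Cl)[C@H](Br)CO | intermediate
3 | (2R)-2-bromo-3-chloro-3-methylbutyl trifluoromethanesulfonate | CC(C)(Cl)[C@H](Br)COS(=O)(=O)C(F)(F)F | intermediate
4 | acetylene | C#C | starting material
5 | ethynyllithium (lithium acetylide) | [Li]C#C | intermediate
6 | lithium 2-ethynyl-2,4,4,5,5-pentamethyl-1,3,2-dioxaborolan-2-uide | [Li+].C#C[B-]1(C)OC(C)(C)C(C)(C)O1 | intermediate
7 | lithium 2-(lithioethynyl)-2,4,4,5,5-pentamethyl-1,3,2-dioxaborolan-2-uide | [Li+].[Li]C#C[B-]1(C)OC(C)(C)C(C)(C)O1 | intermediate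
8 | lithium 2-[(4R)-4-bromo-5-chloro-5-methylhex-1-yn-1-yl]-2,4,4,5,5-pentamethyl-1,3,2-dioxaborolan-2-uide | [Li+].C[B-]1(OC(C)(C)C(C)(C)O1)C#CC[C@@H](Br)C(C)(C)Cl | intermediate
9 | 2-[(2Z,5R)-5-bromo-6-chloro-6-methylhept-2-en-2-yl]-4,4,5,5-tetramethyl-1,3,2-dioxaborolane | C/C(B1OC(C)(C)C(C)(C)O1)=C\C[C@@H](Br)C(C)(C)Cl | intermediate
10 | lithium 2-[(2Z,5R)-5-bromo-6-chloro-6-methylhept-2-en-2-yl]-2-(chloromethyl)-4,4,5,5-tetramethyl-1,3,2-dioxaborolan-2-uide | [Li+].C/C(=C\C[C@@H](Br)C(C)(C)Cl)[B-]1(CCl)OC(C)(C)C(C)(C)O1 | intermediate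
11 | 2-[(2E,5R)-5-bromo-6-chloro-2,6-dimethylhept-2-en-1-yl]-4,4,5,5-tetramethyl-1,3,2-dioxaborolane | B1(OC(C)(C)C(C)(C)O1)C/C(C)=C/C[C@@H](Br)C(C)(C)Cl | intermediate
12 | (2E,5R)-5-bromo-6-chloro-2,6-dimethylhept-2-en-1-ol | OC/C(C)=C/C[C@@H](Br)C(C)(C)Cl | intermediate
13 | (2R,3S,5R)-3,5-dibromo-2,6-dichloro-2,6-dimethylheptan-1-ol | CC(C)(Cl)[C@H](Br)C[C@H](Br)[C@](C)(Cl)CO | intermediate
14 | (2R,3S,5R)-3,5-dibromo-2,6-dichloro-2,6-dimethylheptanal | CC(C)(Cl)[C@H](Br)C[C@H](Br)[C@](C)(Cl)C=O | intermediate
15 | lithium (2R,3R,4S,6R)-4,6-dibromo-1,3,7-trichloro-3,7-dimethyloctan-2-olate | [Li+].CC(C)(Cl)[C@H](Br)C[C@H](Br)[C@](C)(Cl)[C@H]([O-])CCl | intermediate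
16 | (2R)-2-[(2R,3S,5R)-3,5-dibromo-2,6-dichloro-6-methylheptan-2-yl]oxirane, i.e. (2R,3R,4S,6R)-4,6-dibromo-3,7-dichloro-1,2-epoxy-3,7-dimethyloctane | CC(C)(Cl)[C@H](Br)C[C@H](Br)[C@](C)(Cl)[C@H]1CO1 | target

**Total step count:** 7. **Longest linear sequence:** 7 (1 → 16; acetylene 4 enters in step 3).

**Steps most likely to fail**

Step 3 (the proposed new step). The alkynyl boronate complex may dissociate back to the acetylide, be protonated at a pinacol oxygen instead of at carbon, or rearrange with loss of E/Z purity. The fallback is known chemistry and sets out from triflate 3. Alkylation with 1-propynyllithium (THF/DMPU, −78 °C) gives (5R)-5-bromo-6-chloro-6-methylhept-2-yne F1. Syn-hydroboration with HBpin and catalytic Cp2ZrHCl places boron on the less hindered, methyl-bearing alkyne carbon with hydrogen cis to it. This gives alkenyl boronate 9 after removal of the minor regioisomer, and the route resumes at step 4 with the Matteson 1,2-shift unchanged.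

Step 5. Chloride may open the bromonium ion at the secondary carbon instead of the tertiary one, and catalyst control on this polyhalogenated alcohol may be incomplete. The fallback sets out from 12 and builds the two centres through an epoxide. Sharpless asymmetric epoxidation (Ti(OiPr)4, D-(−)-diethyl tartrate, t-BuOOH, 4 Å sieves, CH2Cl2, −20 °C) gives [(2R,3R)-3-[(2R)-2-bromo-3-chloro-3-methylbutyl]-2-methyloxiran-2-yl]methanol F2. Ti(OiPr)4-assisted opening with a bromide source (Et2NH·HBr) at the oxirane carbon remote from the CH2OH group, with inversion, gives (2R,3S,5R)-3,5-dibromo-6-chloro-2,6-dimethylheptane-1,2-diol F3. Dry HCl in CH2Cl2 at 0 °C then converts only the tertiary alcohol into the chloride through the bridged bromonium ion (retention, chlorine anti to bromine), which returns the route to 13.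

Step 7. The substrate-controlled selectivity at C2 may be modest, and the basic carbenoid may cause loss of HBr. The fallback sets out from 14 and puts C2 under reagent control. Chloromethyllithium addition with an acetic acid quench at −78 °C gives (3R,4S,6R)-4,6-dibromo-1,3,7-trichloro-3,7-dimethyloctan-2-ol F4 as a mixture of C2 epimers. Dess–Martin oxidation gives (3R,4S,6R)-4,6-dibromo-1,3,7-trichloro-3,7-dimethyloctan-2-one F5. Corey–Bakshi–Shibata reduction (oxazaborolidine enantiomer that gives the 2R alcohol, BH3·SMe2) gives (2R,3R,4S,6R)-4,6-dibromo-1,3,7-trichloro-3,7-dimethyloctan-2-ol F6. K2CO3 in MeOH closes the oxirane and returns the route to 16.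

**Further compounds**
F1 | step 3 | (5R)-5-bromo-6-chloro-6-methylhept-2-yne | CC#CC[C@@H](Br)C(C)(C)Cl
F2 | step 5 | [(2R,3R)-3-[(2R)-2-bromo-3-chloro-3-methylbutyl]-2-methyloxiran-2-yl]methanol | OC[C@@]1(C)O[C@@H]1C[C@@H](Br)C(C)(C)Cl
F3 | step 5 | (2R,3S,5R)-3,5-dibromo-6-chloro-2,6-dimethylheptane-1,2-diol | CC(C)(Cl)[C@H](Br)C[C@H](Br)[C@](C)(O)CO
F4 | step 7 | (3R,4S,6R)-4,6-dibromo-1,3,7-trichloro-3,7-dimethyloctan-2-ol (both C2 epimers) | CC(C)(Cl)[C@H](Br)C[C@H](Br)[C@](C)(Cl)C(O)CCl
F5 | step 7 | (3R,4S,6R)-4,6-dibromo-1,3,7-trichloro-3,7-dimethyloctan-2-one | CC(C)(Cl)[C@H](Br)C[C@H](Br)[C@](C)(Cl)C(=O)CCl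
F6 | step 7 | (2R,3R,4S,6R)-4,6-dibromo-1,3,7-trichloro-3,7-dimethyloctan-2-ol | CC(C)(Cl)[C@H](Br)C[C@H](Br)[C@](C)(Cl)[C@H](O)CCl
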